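**Plan**

- Retrosynthetic cuts: the five O–benzyl bonds (made last), then the interflavanyl C4(ring C)–C6(ring D) bond. In the lower unit the C3–H and C2–H bonds lead back to a flat 3-acetoxyflavylium cation, and O1–C2 plus C3=C4 of ring F lead back to a salicylaldehyde and an α-acetoxy aryl ketone. In the upper unit C4–H, O1–C2 and Cα=Cβ lead back to a chalcone.
- Enabling feature: in ring F, C2 carries both O1 and ring E and C3 carries oxygen, so ring F is the reduced form of a 3-oxygenated 2-arylbenzopyrylium ring. It can therefore be closed through O1–C2 by attack of the ring D phenol oxygen on an aryl ketone carbon, driven by aromatisation, with C2 and C3 left trigonal.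
- Forward order: ring F as a pyrylium, then the flavan-3-one, then the 2,3-cis lower unit; ring C of the upper unit via chalcone epoxide, dihydroflavonol and flavan-3,4-diol; C4→C6 union; global debenzylation.
- Stereochemistry: lower C2 and C3 (2S,3S) are set together by one catalyst-controlled hydrogenation with dynamic kinetic resolution of the C2-labile flavan-3-one. Upper C3 comes from a Juliá–Colonna epoxidation, upper C2 from trans-selective epoxide opening, and upper C4 from attack anti to the 3-hydroxyl in the coupling.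

Key step: step 3

Assumption: the four benzyl-protected aromatic starting materials are taken as commercial.
Assumption: RuCl2[(S)-Xyl-SDP][(R,R)-DPEN] (Xyl-SDP = 7,7'-bis[bis(3,5-dimethylphenyl)phosphino]-1,1'-spirobiindane, DPEN = 1,2-diphenylethane-1,2-diamine) is assumed to give the (2S,3S) alcohol by analogy with cis-selective reductions of 2-arylcycloalkanones; if the sense proves opposite, the mirror-image complex is used.

**Route**

Step 1
Reactants: 1 1-[3,4-bis(benzyloxy)phenyl]ethanone
Product: 2 2-bromo-1-[3,4-bis(benzyloxy)phenyl]ethanone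
Conditions: CuBr2 (2.1 equiv), EtOAc/CHCl3, reflux
Reagents that add atoms: copper dibromide, Br[Cu]Br
Why: Enol-mediated α-bromination of an aryl methyl ketone by CuBr2 is selective for the side chain over the benzyloxylated ring; no stereocentre is formed.

Step 2
Reactants: 2 2-bromo-1-[3,4-bis(benzyloxy)phenyl]ethanone
Product: 3 2-[3,4-bis(benzyloxy)phenyl]-2-oxoethyl acetate
Conditions: KOAc, DMF, rt
Reagents that add atoms: potassium acetate, CC(=O)[O-].[K+]
Why: SN2 displacement of the phenacyl bromide by acetate installs the oxygen that becomes O3 of ring F; no stereocentre is formed.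

Step 3
Reactants: 3 2-[3,4-bis(benzyloxy)phenyl]-2-oxoethyl acetate; 4 4-(benzyloxy)-2-hydroxybenzaldehyde
Product: 6 3-(acetyloxy)-7-(benzyloxy)-2-[3,4-bis(benzyloxy)phenyl]chromenylium chloride, via hydroxy enone 5 (not isolated)
Conditions: dry HCl (gas), EtOAc, 0 °C then 4 °C, 48 h; salt precipitated with Et2O
Reagents that add atoms: hydrogen chloride, Cl
Why: Acid-catalysed crossed aldol condensation joins the CH2OAc carbon of 3 (future C3) to the aldehyde carbon of 4 (future C4) to give enone 5, whose E and Z forms interconvert in HCl; in the form with ring D cis to the aroyl group the ring D phenol oxygen adds to the protonated aryl ketone carbon to give a cyclic hemiketal, and loss of water gives the benzopyrylium cation. The closest known reaction type is the classical acid-mediated synthesis of 3-acyloxyflavylium (anthocyanidin) salts from salicylaldehydes and ω-acyloxyacetophenones. Ring F is closed by O1–C2 bond formation in a 6-exo-trig attack on the C2=O group, and aromatisation makes the closure irreversible. No stereocentre is formed: C2 and C3 are deliberately left trigonal so that both are set together in step 5. The step needs cross- rather than self-condensation and closure through the correct oxygen; the first is secured because only 3 can enolise and only 4 carries an aldehyde, the second because only the ortho hydroxyl of ring D can reach C2 while the para oxygen is benzylated.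

Step 4
Reactants: 6 3-(acetyloxy)-7-(benzyloxy)-2-[3,4-bis(benzyloxy)phenyl]chromenylium chloride
Product: 8 rac-7-(benzyloxy)-2-[3,4-bis(benzyloxy)phenyl]-2H-chromen-3(4H)-one, via flavene enol acetate 7 (not isolated)
Conditions: Hantzsch ester (diethyl 2,6-dimethyl-1,4-dihydropyridine-3,5-dicarboxylate, 1.1 equiv), CH2Cl2, 0 °C; then K2CO3 (1.5 equiv), MeOH, 0 °C, argon
Reagents that add atoms: none
Why: NADH-model hydride transfer from the 1,4-dihydropyridine to the benzopyrylium cation (at C4, or at C2, both adducts being enol acetates of the same ketone), then methanolysis of the enol acetate and C-protonation, should give the flavan-3-one; C2 forms racemic and is left configurationally labile on purpose.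

Step 5
Reactants: 8 rac-7-(benzyloxy)-2-[3,4-bis(benzyloxy)phenyl]-2H-chromen-3(4H)-one
Product: 9 (2S,3S)-7-(benzyloxy)-2-[3,4-bis(benzyloxy)phenyl]-3,4-dihydro-2H-chromen-3-ol
Conditions: RuCl2[(S)-Xyl-SDP][(R,R)-DPEN] (1 mol %), KOtBu (20 mol %), H2 (50 atm), iPrOH/toluene, rt
Reagents that add atoms: none
Why: Noyori-type asymmetric hydrogenation with dynamic kinetic resolution, as known for 2-arylcycloalkanones and α-aryloxy ketones: C2–H (α to the ketone, benzylic to ring E, bearing O1) epimerises through the enolate while the chiral catalyst reduces one enantiomer faster and delivers hydride to C3=O anti to the 2-aryl group, so C2 (S) and C3 (S) should be set together, 2,3-cis, by catalyst control.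

Step 6
Reactants: 10 1-[4-(benzyloxy)-2-hydroxyphenyl]ethanone
Product: 11 1-[4-(benzyloxy)-2-(methoxymethoxy)phenyl]ethanone
Conditions: NaH, DMF, 0 °C; then MOMCl, 0 °C to rt
Reagents that add atoms: chloromethyl methyl ether, COCCl
Why: Williamson-type O-alkylation masks the chelated ortho hydroxyl so that the enone of step 8 is not lost to base-mediated cyclisation; no stereocentre is formed.

Step 7
Reactants: 11 1-[4-(benzyloxy)-2-(methoxymethoxy)phenyl]ethanone; 12 4-(benzyloxy)benzaldehyde
Product: 13 (E)-1-[4-(benzyloxy)-2-(methoxymethoxy)phenyl]-3-[4-(benzyloxy)phenyl]prop-2-en-1-one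
Conditions: KOH (aq.), EtOH, rt
Reagents that add atoms: none
Why: Claisen–Schmidt condensation of a methyl ketone with a non-enolisable aldehyde should give the (E)-chalcone under thermodynamic control.

Step 8
Reactants: 13 (E)-1-[4-(benzyloxy)-2-(methoxymethoxy)phenyl]-3-[4-(benzyloxy)phenyl]prop-2-en-1-one
Product: 14 [(2R,3S)-3-[4-(benzyloxy)phenyl]oxiran-2-yl][4-(benzyloxy)-2-(methoxymethoxy)phenyl]methanone
Conditions: poly-L-leucine, urea–hydrogen peroxide, DBU, THF, rt
Reagents that add atoms: urea–hydrogen peroxide, NC(N)=O.OO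
Why: Juliá–Colonna epoxidation: hydroperoxide adds to the enone held on the helical poly-L-leucine, which directs attack to one face and should give the (αR,βS)-trans epoxide, fixing the later C3 of the upper unit.

Step 9
Reactants: 14 [(2R,3S)-3-[4-(benzyloxy)phenyl]oxiran-2-yl][4-(benzyloxy)-2-(methoxymethoxy)phenyl]methanone
Product: 16 (2R,3R)-7-(benzyloxy)-2-[4-(benzyloxy)phenyl]-3-hydroxy-2,3-dihydro-4H-chromen-4-one, via free phenol epoxide 15 (not isolated)
Conditions: conc. HCl, MeOH/THF, 50 °C
Reagents that add atoms: none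
Why: Acidic methanolysis removes the MOM acetal and the freed phenol opens the epoxide at the p-benzyloxybenzylic carbon in a 6-endo mode (chalcone epoxide to dihydroflavonol cyclisation) with inversion there, so C3 (R) comes from the epoxide and C2 (R) ends trans to it, the trans isomer also being the thermodynamic one.

Step 10
Reactants: 16 (2R,3R)-7-(benzyloxy)-2-[4-(benzyloxy)phenyl]-3-hydroxy-2,3-dihydro-4H-chromen-4-one
Product: 17 (2R,3S,4R)-7-(benzyloxy)-2-[4-(benzyloxy)phenyl]-3,4-dihydro-2H-chromene-3,4-diol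
Conditions: NaBH4, MeOH/THF, 0 °C
Reagents that add atoms: none
Why: Borohydride reduction of the aryl ketone of a 2,3-trans dihydroflavonol should give mainly the 3,4-trans diol by axial hydride delivery; the C4 configuration is of no consequence because this centre is ionised in step 11.

Step 11
Reactants: 17 (2R,3S,4R)-7-(benzyloxy)-2-[4-(benzyloxy)phenyl]-3,4-dihydro-2H-chromene-3,4-diol; 9 (2S,3S)-7-(benzyloxy)-2-[3,4-bis(benzyloxy)phenyl]-3,4-dihydro-2H-chromen-3-ol
Product: 18 penta-O-benzyl ether of 19 (benzyl on upper O7 and O4' and on lower O7, O3' and O4'; all five stereocentres as in 19)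
Conditions: Yb(OTf)3 (10 mol %), CH2Cl2, 0 °C to rt; 9 in threefold excess, unreacted 9 recovered by chromatography
Reagents that add atoms: none
Why: Dehydrative Friedel–Crafts-type flavan-4-yl arylation with water as the only coproduct: the water-tolerant Lewis acid catalyst ionises C4–OH of 17 to a benzylic cation stabilised by O1 (ortho) and the 7-benzyloxy group (para), ring D of 9 should attack through C6 (para to O1, ortho to O7) because C8 is flanked by two oxygens, and approach anti to the 3-hydroxyl should set C4 as the 3,4-trans (4α) centre, the excess of 9 limiting self-condensation of 17.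

Step 12
Reactants: 18 penta-O-benzyl ether of 19
Product: 19 (2R,3S,4R)-4-[(2S,3S)-2-(3,4-dihydroxyphenyl)-3,7-dihydroxy-3,4-dihydro-2H-chromen-6-yl]-2-(4-hydroxyphenyl)-3,4-dihydro-2H-chromene-3,7-diol
Conditions: H2 (1 atm), Pd(OH)2/C, THF/MeOH/H2O, rt
Reagents that add atoms: none
Why: Hydrogenolysis of the five aryl benzyl ethers over Pd(OH)2/C should leave the interflavanyl C–C bond, the ring C–O bonds and all five stereocentres untouched.

**Compound list**

1 | 1-[3,4-bis(benzyloxy)phenyl]ethanone | CC(=O)c1ccc(OCc2ccccc2)c(OCc2ccccc2)c1 | starting material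
2 | 2-bromo-1-[3,4-bis(benzyloxy)phenyl]ethanone | O=C(CBr)c1ccc(OCc2ccccc2)c(OCc2ccccc2)c1 | intermediate
3 | 2-[3,4-bis(benzyloxy)phenyl]-2-oxoethyl acetate | CC(=O)OCC(=O)c1ccc(OCc2ccccc2)c(OCc2ccccc2)c1 | intermediate
4 | 4-(benzyloxy)-2-hydroxybenzaldehyde | O=Cc1ccc(OCc2ccccc2)cc1O | starting material
5 | (E)-3-[4-(benzyloxy)-2-hydroxyphenyl]-1-[3,4-bis(benzyloxy)phenyl]-1-oxoprop-2-en-2-yl acetate (cyclisation-competent isomer; not isolated) | CC(=O)O/C(=C/c1ccc(OCc2ccccc2)cc1O)C(=O)c1ccc(OCc2ccccc2)c(OCc2ccccc2)c1 | intermediate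
6 | 3-(acetyloxy)-7-(benzyloxy)-2-[3,4-bis(benzyloxy)phenyl]chromenylium chloride | CC(=O)Oc1cc2ccc(OCc3ccccc3)cc2[o+]c1-c1ccc(OCc2ccccc2)c(OCc2ccccc2)c1.[Cl-] | intermediate
7 | 7-(benzyloxy)-2-[3,4-bis(benzyloxy)phenyl]-4H-chromen-3-yl acetate (not isolated) | CC(=O)OC1=C(c2ccc(OCc3ccccc3)c(OCc3ccccc3)c2)Oc2cc(OCc3ccccc3)ccc2C1 | intermediate
8 | rac-7-(benzyloxy)-2-[3,4-bis(benzyloxy)phenyl]-2H-chromen-3(4H)-one | O=C1Cc2ccc(OCc3ccccc3)cc2OC1c1ccc(OCc2ccccc2)c(OCc2ccccc2)c1 | intermediate
9 | (2S,3S)-7-(benzyloxy)-2-[3,4-bis(benzyloxy)phenyl]-3,4-dihydro-2H-chromen-3-ol | c1cc2c(cc1OCc1ccccc1)O[C@@H](c1ccc(OCc3ccccc3)c(OCc3ccccc3)c1)[C@@H](O)C2 | intermediate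
10 | 1-[4-(benzyloxy)-2-hydroxyphenyl]ethanone | CC(=O)c1ccc(OCc2ccccc2)cc1O | starting material
11 | 1-[4-(benzyloxy)-2-(methoxymethoxy)phenyl]ethanone | CC(=O)c1ccc(OCc2ccccc2)cc1OCOC | intermediate
12 | 4-(benzyloxy)benzaldehyde | O=Cc1ccc(OCc2ccccc2)cc1 | starting material
13 | (E)-1-[4-(benzyloxy)-2-(methoxymethoxy)phenyl]-3-[4-(benzyloxy)phenyl]prop-2-en-1-one | COCOc1cc(OCc2ccccc2)ccc1C(=O)/C=C/c1ccc(OCc2ccccc2)cc1 | intermediate
14 | [(2R,3S)-3-[4-(benzyloxy)phenyl]oxiran-2-yl][4-(benzyloxy)-2-(methoxymethoxy)phenyl]methanone | COCOc1cc(OCc2ccccc2)ccc1C(=O)[C@@H]1O[C@H]1c1ccc(OCc2ccccc2)cc1 | intermediate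
15 | [(2R,3S)-3-[4-(benzyloxy)phenyl]oxiran-2-yl][4-(benzyloxy)-2-hydroxyphenyl]methanone (not isolated) | Oc1cc(OCc2ccccc2)ccc1C(=O)[C@@H]1O[C@H]1c1ccc(OCc2ccccc2)cc1 | intermediate
16 | (2R,3R)-7-(benzyloxy)-2-[4-(benzyloxy)phenyl]-3-hydroxy-2,3-dihydro-4H-chromen-4-one | C(c1ccccc1)Oc1ccc(cc1)[C@H]1Oc2cc(OCc3ccccc3)ccc2C(=O)[C@@H]1O | intermediate
17 | (2R,3S,4R)-7-(benzyloxy)-2-[4-(benzyloxy)phenyl]-3,4-dihydro-2H-chromene-3,4-diol | C(c1ccccc1)Oc1ccc(cc1)[C@H]1Oc2cc(OCc3ccccc3)ccc2[C@@H](O)[C@@H]1O | intermediate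
18 | penta-O-benzyl ether of 19 (2,3-trans-3,4-trans upper unit, 4α→6 link, 2,3-cis lower unit) | C(c1ccccc1)Oc1ccc([C@H]2Oc3cc(OCc4ccccc4)ccc3[C@@H](c3cc4c(cc3OCc3ccccc3)O[C@@H](c3ccc(OCc5ccccc5)c(OCc5ccccc5)c3)[C@@H](O)C4)[C@@H]2O)cc1 | intermediate
19 | (2R,3S,4R)-4-[(2S,3S)-2-(3,4-dihydroxyphenyl)-3,7-dihydroxy-3,4-dihydro-2H-chromen-6-yl]-2-(4-hydroxyphenyl)-3,4-dihydro-2H-chromene-3,7-diol | Oc1ccc([C@H]2Oc3cc(O)ccc3[C@@H](c3cc4c(cc3O)O[C@@H](c3ccc(O)c(O)c3)[C@@H](O)C4)[C@@H]2O)cc1 | target

**Summary**

Total step count: 12. Longest linear sequence: 7 steps (steps 1–5, 11, 12; the branch 6–10, 11, 12 is equally long).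

Steps most likely to fail:

1. Step 5. Epimerisation at C2 may be too slow relative to reduction, or the catalyst may discriminate poorly between the two α-sides of a ketone that is not aryl-conjugated, giving low enantio- or diastereocontrol. Fallback by reduction and classical resolution: from 8, LiBH(sBu)3 in THF at −78 °C should give the racemic 2,3-cis alcohol F1 (hydride anti to the 2-aryl group). Esterification with (S)-2-methoxy-2-phenylacetic acid (DCC, DMAP, CH2Cl2) gives the (2S,3S)-configured (S)-2-methoxy-2-phenylacetate F2 and the (2R,3R)-configured diastereomeric ester F3. F2 is separated by chromatography or crystallisation and saponified (LiOH, THF/H2O) to rejoin the route at 9.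

2. Step 11. The cation from 17 may be captured by ring A of a second molecule of 17 (oligomerisation), by C8 or the 3-hydroxyl of 9, or from the face syn to O3.

3. Step 3. Benzyl ethers may be lost in HCl, or the electron-rich partners may condense sluggishly so that 3 degrades first (partial loss of the acetyl group is harmless, since it is removed in step 4). Fallback that builds ring F with a nitro group as the C3 placeholder, setting out from 4: commercial 3,4-bis(benzyloxy)benzaldehyde and nitromethane (NH4OAc, AcOH, reflux) give the nitrostyrene F4. Aldehyde 4 and F4 with DABCO in MeCN at 60 °C should undergo oxa-Michael addition, Henry closure and dehydration to the racemic 3-nitro-2H-chromene F5. Fe powder in AcOH/H2O at reflux reduces the conjugated nitroalkene and hydrolyses the resulting enamine to rejoin the route at 8.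

**Further compounds**

F1 | step 5 | rac-(2S,3S)-7-(benzyloxy)-2-[3,4-bis(benzyloxy)phenyl]-3,4-dihydro-2H-chromen-3-ol (2,3-cis racemate, one enantiomer drawn) | c1cc2c(cc1OCc1ccccc1)O[C@@H](c1ccc(OCc3ccccc3)c(OCc3ccccc3)c1)[C@@H](O)C2
F2 | step 5 | (2S,3S)-7-(benzyloxy)-2-[3,4-bis(benzyloxy)phenyl]-3,4-dihydro-2H-chromen-3-yl (S)-2-methoxy-2-phenylacetate | c1cc2c(cc1OCc1ccccc1)O[C@@H](c1ccc(OCc3ccccc3)c(OCc3ccccc3)c1)[C@@H](OC(=O)[C@@H](OC)c1ccccc1)C2
F3 | step 5 | (2R,3R)-7-(benzyloxy)-2-[3,4-bis(benzyloxy)phenyl]-3,4-dihydro-2H-chromen-3-yl (S)-2-methoxy-2-phenylacetate | c1cc2c(cc1OCc1ccccc1)O[C@H](c1ccc(OCc3ccccc3)c(OCc3ccccc3)c1)[C@H](OC(=O)[C@@H](OC)c1ccccc1)C2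
F4 | step 3 | (E)-1,2-bis(benzyloxy)-4-(2-nitroethenyl)benzene | [O-][N+](=O)/C=C/c1ccc(OCc2ccccc2)c(OCc2ccccc2)c1
F5 | step 3 | rac-7-(benzyloxy)-2-[3,4-bis(benzyloxy)phenyl]-3-nitro-2H-chromene | [O-][N+](=O)C1=Cc2ccc(OCc3ccccc3)cc2OC1c1ccc(OCc2ccccc2)c(OCc2ccccc2)c1
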